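The target is treated as a central benzene (ring A) that carries dihydrofuran 1, the seven-membered ring with ring B, and dihydrofuran 2 (the trans-2,3-diaryl-dihydrobenzofuran bearing the free 3,5-dihydroxyphenyl group). Everything rests on disconnecting dihydrofuran 2 at the bond between its C3 and the ring A carbon that lies ortho to its own ring oxygen and para to the oxygen of dihydrofuran 1. That electron-rich carbon migrates readily, so dihydrofuran 2 is the ring-contracted form of a flavanone on the same edge of ring A. One oxidative 1,2-aryl shift contracts the pyranone, forms the ring A–C3 bond and leaves a methyl ester on C3. The precursor is the permethylated core bearing a (2R)-2-(4-methoxyphenyl)chroman-4-one.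

Key step: step 13

Labels: ring A carbons are a1 (bears C8H2), a2 (bears C3'), a3 (bears O1'), a4 (CH), a5 (bears O1''), a6 (bears C3''). Ring B is the dioxygenated benzene in the seven-membered ring (b1 on C3', b6 on C7). Dihydrofuran 1 is O1'–C2'–C3' on a3/a2; dihydrofuran 2 is O1''–C2''–C3'' on a5/a6; C7 is the CH(aryl) and C8 the CH2 of the seven-membered ring. In these labels the target is (7S,2'S,3'S,2''R,3''R). Bicyclic and tricyclic intermediates use chromene and furo[3,2-g]chromene locants.

Remark on the structure: ring A carries only two oxygen atoms (on a3 and a5); a1 is carbon-substituted. A phloroglucinol-type building block must therefore give up one oxygen. Here the chelated 5-OH of 5,7-dihydroxychromone is spent as a triflate, and the chromone itself stores the acyl/phenol pair that later becomes the flavanone.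

Assumption 1: the sense of induction of Rh2(R-PTTL)4 (step 6) and of (S)-t-BuPyOx (step 12) is assigned by analogy with simpler substrates; if a model run shows the opposite sense, the antipodal catalyst or ligand is used.

Assumption 2: the cation cyclisation of step 11 is taken to give the C7 configuration of the ampelopsin B series, as the acid-induced ring closure of ε-viniferin-type stilbenes does.

Step 1
Reactants: 1 5,7-dihydroxychromone; 2 4-methoxybenzyl chloride
Product: 3 5-hydroxy-7-[(4-methoxybenzyl)oxy]-4H-chromen-4-one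
Conditions: 2 (1.1 equiv), K2CO3 (1.5 equiv), DMF, 50 °C
Reagents that add atoms: 2 4-methoxybenzyl chloride, COc1ccc(CCl)cc1
Why: Williamson etherification; the 7-OH is the acidic, unhindered phenol while the 5-OH is locked in a hydrogen bond to the C4 carbonyl, so mono-alkylation at O7 is expected.

Step 2
Reactants: 3 5-hydroxy-7-[(4-methoxybenzyl)oxy]-4H-chromen-4-one
Product: 4 5-hydroxy-6-iodo-7-[(4-methoxybenzyl)oxy]-4H-chromen-4-one
Conditions: BnMe3N·ICl2 (1.05 equiv), CaCO3, CH2Cl2/MeOH, rt
Reagents that add atoms: benzyltrimethylammonium dichloroiodate, C[N+](C)(C)Cc1ccccc1.Cl[I-]Cl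
Why: Electrophilic aromatic iodination; the chelated 5-OH directs the buffered dichloroiodate to its ortho position C6, the pattern known for 5-hydroxy-7-alkoxy chromones and flavones, and CaCO3 keeps the medium mild enough for the benzyl ether.

Step 3
Reactants: 4 5-hydroxy-6-iodo-7-[(4-methoxybenzyl)oxy]-4H-chromen-4-one
Product: 5 6-iodo-7-[(4-methoxybenzyl)oxy]-4-oxo-4H-chromen-5-yl trifluoromethanesulfonate
Conditions: Tf2O, pyridine, CH2Cl2, 0 °C
Reagents that add atoms: trifluoromethanesulfonic anhydride, O=S(=O)(OS(=O)(=O)C(F)(F)F)C(F)(F)F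
Why: O-sulfonylation of the only free phenol turns the oxygen that the target does not contain into a leaving group for the later C–C coupling at a1.

Step 4
Reactants: 5 6-iodo-7-[(4-methoxybenzyl)oxy]-4-oxo-4H-chromen-5-yl trifluoromethanesulfonate; 6 methyl bromoacetate (as its zinc reagent)
Product: 7 methyl 2-{7-[(4-methoxybenzyl)oxy]-4-oxo-5-(triflyloxy)-4H-chromen-6-yl}acetate
Conditions: BrZnCH2CO2Me (2 equiv; from 6, Zn dust, THF), Pd[P(t-Bu)3]2 (5 mol%), THF, rt
Reagents that add atoms: bromo(2-methoxy-2-oxoethyl)zinc (made from 6), COC(=O)C[Zn]Br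
Why: Negishi coupling of a Reformatsky reagent (palladium-catalysed ester α-arylation); with the bulky trialkylphosphine catalyst oxidative addition occurs at C–I far faster than at the aryl triflate, and the zinc enolate is too weak a nucleophile to add to the chromone.

Step 5
Reactants: 7 methyl 2-{7-[(4-methoxybenzyl)oxy]-4-oxo-5-(triflyloxy)-4H-chromen-6-yl}acetate
Product: 8 methyl 2-diazo-2-{7-[(4-methoxybenzyl)oxy]-4-oxo-5-(triflyloxy)-4H-chromen-6-yl}acetate
Conditions: p-ABSA (1.3 equiv), DBU, MeCN, 0 °C → rt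
Reagents that add atoms: 4-acetamidobenzenesulfonyl azide, CC(=O)Nc1ccc(cc1)S(=O)(=O)N=[N+]=[N-]
Why: Regitz diazo transfer to the methylene activated by both the ester and the electron-poor aryl ring; the non-nucleophilic amidine base leaves triflate and chromone intact.

Step 6
Reactants: 8 methyl 2-diazo-2-{7-[(4-methoxybenzyl)oxy]-4-oxo-5-(triflyloxy)-4H-chromen-6-yl}acetate
Product: 10 methyl (2S,3S)-2-(4-methoxyphenyl)-5-oxo-4-(triflyloxy)-2,3-dihydro-5H-furo[3,2-g]chromene-3-carboxylate (trans), via cis-ester 9 (not isolated)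
Conditions: Rh2(R-PTTL)4 (1 mol%), toluene, −60 °C; then DBU (0.3 equiv), rt → 40 °C
Reagents that add atoms: none
Why: Dirhodium-carbenoid intramolecular 1,5-C–H insertion into the electron-rich benzylic ether C–H closes dihydrofuran 1, the chiral phthaloyl-tert-leucinate ligands choosing one enantiotopic hydrogen so that C2 is set as S in cis-ester 9, and DBU then epimerises the acidic C3 to the more stable trans ester without touching C2.

Step 7
Reactants: 10 methyl (2S,3S)-2-(4-methoxyphenyl)-5-oxo-4-(triflyloxy)-2,3-dihydro-5H-furo[3,2-g]chromene-3-carboxylate; 11 (E)-2-(4-methoxyphenyl)ethenylboronic acid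
Product: 12 methyl (2S,3S)-2-(4-methoxyphenyl)-4-[(E)-2-(4-methoxyphenyl)ethenyl]-5-oxo-2,3-dihydro-5H-furo[3,2-g]chromene-3-carboxylate
Conditions: 11 (1.5 equiv), Pd(OAc)2 (5 mol%), SPhos (10 mol%), K3PO4, toluene, 80 °C
Reagents that add atoms: 11 (E)-2-(4-methoxyphenyl)ethenylboronic acid, COc1ccc(/C=C/B(O)O)cc1
Why: Suzuki–Miyaura coupling of the carbonyl-activated aryl triflate with retention of the E geometry; the styryl group is introduced only now so that no alkene is present during the carbenoid step.

Step 8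
Reactants: 12 methyl (2S,3S)-2-(4-methoxyphenyl)-4-[(E)-2-(4-methoxyphenyl)ethenyl]-5-oxo-2,3-dihydro-5H-furo[3,2-g]chromene-3-carboxylate
Product: 13 (2S,3S)-2-(4-methoxyphenyl)-4-[(E)-2-(4-methoxyphenyl)ethenyl]-5-oxo-2,3-dihydro-5H-furo[3,2-g]chromene-3-carboxylic acid
Conditions: Me3SnOH (5 equiv), ClCH2CH2Cl, 80 °C; then 1 M HCl wash
Reagents that add atoms: trimethyltin hydroxide, C[Sn](C)(C)O
Why: Trimethyltin hydroxide cleaves the methyl ester through a tin carboxylate under near-neutral conditions (a known mild ester hydrolysis), which avoids hydroxide-induced opening of the 4-pyranone ring; C2 is unaffected.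

Step 9
Reactants: 13 (2S,3S)-2-(4-methoxyphenyl)-4-[(E)-2-(4-methoxyphenyl)ethenyl]-5-oxo-2,3-dihydro-5H-furo[3,2-g]chromene-3-carboxylic acid
Product: 14 1,3-dioxoisoindolin-2-yl (2S,3S)-2-(4-methoxyphenyl)-4-[(E)-2-(4-methoxyphenyl)ethenyl]-5-oxo-2,3-dihydro-5H-furo[3,2-g]chromene-3-carboxylate
Conditions: N-hydroxyphthalimide, DIC, DMAP (cat.), CH2Cl2, rt
Reagents that add atoms: N-hydroxyphthalimide, O=C1c2ccccc2C(=O)N1O
Why: Carbodiimide (Steglich-type) esterification gives the redox-active ester needed for single-electron decarboxylation.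

Step 10
Reactants: 14 the N-acyloxyphthalimide of acid 13; 15 1-bromo-3,5-dimethoxybenzene (as its zinc reagent)
Product: 16 (2S,3S)-3-(3,5-dimethoxyphenyl)-2-(4-methoxyphenyl)-4-[(E)-2-(4-methoxyphenyl)ethenyl]-2,3-dihydro-5H-furo[3,2-g]chromen-5-one
Conditions: ArZnCl·LiCl (3 equiv; from 15, Mg, LiCl, THF, then ZnCl2), NiCl2·glyme (20 mol%), 4,4'-di-tert-butyl-2,2'-bipyridine (40 mol%), THF/DMF, rt
Reagents that add atoms: (3,5-dimethoxyphenyl)zinc chloride (made from 15), COc1cc(OC)cc([Zn]Cl)c1
Why: Nickel-catalysed decarboxylative Negishi arylation of a redox-active ester; electron transfer and loss of CO2 give a planar benzylic C3 radical that is arylated on the face opposite the C2 aryl group, so ring B is installed trans and C3 (C3' of the target) becomes S under control of C2.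

Step 11
Reactants: 16 (2S,3S)-3-(3,5-dimethoxyphenyl)-2-(4-methoxyphenyl)-4-[(E)-2-(4-methoxyphenyl)ethenyl]-2,3-dihydro-5H-furo[3,2-g]chromen-5-one
Product: 17 (7S,2'S,3'S)-chromone-fused core (ring A, ring B, seven-membered ring, dihydrofuran 1, 4H-pyran-4-one on the a5–a6 edge)
Conditions: CF3CO2H/CH2Cl2 (1:4), 0 °C → rt
Reagents that add atoms: none
Why: Intramolecular Friedel–Crafts alkylation (cation–arene cyclisation of the ε-viniferin to ampelopsin B type); protonation at C8 gives the 4-methoxybenzylic cation at C7, which ring B carbon b6 (ortho and para to methoxy) attacks to close the seven-membered ring, the C3' centre holding ring B on one face so that the C7 aryl group and the C3'–C2' bond end on opposite faces of the new ring (7S).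

Step 12
Reactants: 17 (7S,2'S,3'S)-chromone-fused core; 18 (4-methoxyphenyl)boronic acid
Product: 19 (7S,2'S,3'S,2''R)-flavanone (core with a 2''-(4-methoxyphenyl)chroman-4''-one on the a5–a6 edge)
Conditions: 18 (2.5 equiv), Pd(OCOCF3)2 (10 mol%), (S)-t-BuPyOx (12 mol%), NH4PF6 (30 mol%), H2O (5 equiv), ClCH2CH2Cl, 60 °C
Reagents that add atoms: 18 (4-methoxyphenyl)boronic acid, COc1ccc(B(O)O)cc1
Why: Palladium-catalysed asymmetric conjugate addition of an arylboronic acid to a chromone; the cationic aryl-palladium pyridine-oxazoline complex delivers the aryl group to one face of C2'', far from the existing stereocentres, so the ligand alone sets 2''R and protonation of the palladium enolate gives the flavanone.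

Step 13
Reactants: 19 (7S,2'S,3'S,2''R)-flavanone
Product: 22 (7S,2'S,3'S,2''R,3''R)-methyl ester (core with trans methyl 2''-(4-methoxyphenyl)-dihydrofuran-3''-carboxylate as dihydrofuran 2), via enol ether 20 (not isolated), via iodane adduct 21 (not isolated)
Conditions: PhI(OAc)2 (1.2 equiv), H2SO4 (1 equiv), HC(OMe)3/MeOH, 0 °C → rt
Reagents that add atoms: methanol, CO; trimethyl orthoformate, COC(OC)OC
Why: Acid and trimethyl orthoformate turn ketone 19 into enol ether 20, which attacks the trivalent iodine electrophile through C3'' on the face remote from the C2'' aryl group while methanol adds to C4'', giving adduct 21; ring A carbon a6, anti-periplanar to the equatorial C3''–I bond, then shifts from C4'' to C3'' as iodobenzene leaves, and the dimethoxycarbenium ion left at C4'' collapses to the methyl ester. The closest known reaction is this very type, the oxidative rearrangement of flavanones to methyl trans-2-aryl-2,3-dihydrobenzofuran-3-carboxylates by hypervalent iodine reagents or thallium trinitrate, a semipinacol-like 1,2-aryl shift. Dihydrofuran 2 is closed by ring contraction and not by a cyclisation: the a6–C4'' bond of the pyranone is traded for the a6–C3'' bond through a bridged arenium-type transition state. The new stereocentre C3'' is controlled by C2'': iodine enters anti to the 4-methoxyphenyl group and the migration inverts C3'', which places the ester trans to that aryl group, also the thermodynamically preferred arrangement. The selectivity required is migration of ring A instead of the C2'' aryl group (isoflavone) or plain dehydrogenation (flavone); it is secured by the equatorial C2'' aryl group, which cannot align with the C3''–I bond, and by the high migratory aptitude of a6, ortho to O1'' and para to O1'. C2'' takes no part, so the configuration set in step 12 is carried over unchanged.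

Step 14
Reactants: 22 (7S,2'S,3'S,2''R,3''R)-methyl ester
Product: 23 (7S,2'S,3'S,2''R,3''R)-carboxylic acid
Conditions: LiOH·H2O (5 equiv), THF/MeOH/H2O, rt; then 1 M HCl
Reagents that add atoms: lithium hydroxide, [Li+].[OH-]
Why: Saponification of the trans methyl ester; base can only hold C3'' in the trans series already present, and the base-sensitive pyranone is gone.

Step 15
Reactants: 23 (7S,2'S,3'S,2''R,3''R)-carboxylic acid
Product: 24 N-acyloxyphthalimide of acid 23
Conditions: N-hydroxyphthalimide, DIC, DMAP (cat.), CH2Cl2, rt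
Reagents that add atoms: N-hydroxyphthalimide, O=C1c2ccccc2C(=O)N1O
Why: Carbodiimide (Steglich-type) esterification gives the redox-active ester for the second decarboxylative coupling.

Step 16
Reactants: 24 N-acyloxyphthalimide of acid 23; 15 1-bromo-3,5-dimethoxybenzene (as its zinc reagent)
Product: 25 hepta-O-methyl ether of the target (7S,2'S,3'S,2''R,3''R)
Conditions: ArZnCl·LiCl (3 equiv; from 15, Mg, LiCl, THF, then ZnCl2), NiCl2·glyme (20 mol%), 4,4'-di-tert-butyl-2,2'-bipyridine (40 mol%), THF/DMF, rt
Reagents that add atoms: (3,5-dimethoxyphenyl)zinc chloride (made from 15), COc1cc(OC)cc([Zn]Cl)c1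
Why: Nickel-catalysed decarboxylative Negishi arylation as in step 10; the planar benzylic C3'' radical is arylated on the face opposite the C2'' aryl group, giving trans (3''R) dihydrofuran 2 under control of the C2'' centre.

Step 17
Reactants: 25 hepta-O-methyl ether of the target
Product: 26 CNP0136963.1 (target)
Conditions: BBr3 (15 equiv), CH2Cl2, −78 °C → rt; MeOH quench
Reagents that add atoms: none
Why: Lewis-acid cleavage of the seven aryl methyl ethers with BBr3; both dihydrobenzofurans are the trans (thermodynamic) isomers and their C3 centres are fixed, so any reversible opening at a benzylic C–O bond returns the same configuration.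

Compound list
1 | 5,7-dihydroxy-4H-chromen-4-one (5,7-dihydroxychromone) | O=c1ccoc2cc(O)cc(O)c12 | starting material
2 | 4-methoxybenzyl chloride | COc1ccc(CCl)cc1 | starting material
3 | 5-hydroxy-7-[(4-methoxybenzyl)oxy]-4H-chromen-4-one | O=c1ccoc2cc(OCc3ccc(OC)cc3)cc(O)c12 | intermediate
4 | 5-hydroxy-6-iodo-7-[(4-methoxybenzyl)oxy]-4H-chromen-4-one | O=c1ccoc2cc(OCc3ccc(OC)cc3)c(I)c(O)c12 | intermediate
5 | 6-iodo-7-[(4-methoxybenzyl)oxy]-4-oxo-4H-chromen-5-yl trifluoromethanesulfonate | O=c1ccoc2cc(OCc3ccc(OC)cc3)c(I)c(OS(=O)(=O)C(F)(F)F)c12 | intermediate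
6 | methyl bromoacetate | COC(=O)CBr | starting material
7 | methyl 2-{7-[(4-methoxybenzyl)oxy]-4-oxo-5-(triflyloxy)-4H-chromen-6-yl}acetate | O=c1ccoc2cc(OCc3ccc(OC)cc3)c(CC(=O)OC)c(OS(=O)(=O)C(F)(F)F)c12 | intermediate
8 | methyl 2-diazo-2-{7-[(4-methoxybenzyl)oxy]-4-oxo-5-(triflyloxy)-4H-chromen-6-yl}acetate | O=c1ccoc2cc(OCc3ccc(OC)cc3)c(C(=[N+]=[N-])C(=O)OC)c(OS(=O)(=O)C(F)(F)F)c12 | intermediate
9 | methyl (2S,3R)-2-(4-methoxyphenyl)-5-oxo-4-(triflyloxy)-2,3-dihydro-5H-furo[3,2-g]chromene-3-carboxylate (cis) | COC(=O)[C@H]1[C@@H](c2ccc(OC)cc2)Oc2cc3occc(=O)c3c(OS(=O)(=O)C(F)(F)F)c21 | intermediate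
10 | methyl (2S,3S)-2-(4-methoxyphenyl)-5-oxo-4-(triflyloxy)-2,3-dihydro-5H-furo[3,2-g]chromene-3-carboxylate (trans) | COC(=O)[C@@H]1[C@@H](c2ccc(OC)cc2)Oc2cc3occc(=O)c3c(OS(=O)(=O)C(F)(F)F)c21 | intermediate
11 | (E)-2-(4-methoxyphenyl)ethenylboronic acid | COc1ccc(/C=C/B(O)O)cc1 | starting material
12 | methyl (2S,3S)-2-(4-methoxyphenyl)-4-[(E)-2-(4-methoxyphenyl)ethenyl]-5-oxo-2,3-dihydro-5H-furo[3,2-g]chromene-3-carboxylate | COC(=O)[C@@H]1[C@@H](c2ccc(OC)cc2)Oc2cc3occc(=O)c3c(/C=C/c3ccc(OC)cc3)c21 | intermediate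
13 | (2S,3S)-2-(4-methoxyphenyl)-4-[(E)-2-(4-methoxyphenyl)ethenyl]-5-oxo-2,3-dihydro-5H-furo[3,2-g]chromene-3-carboxylic acid | OC(=O)[C@@H]1[C@@H](c2ccc(OC)cc2)Oc2cc3occc(=O)c3c(/C=C/c3ccc(OC)cc3)c21 | intermediate
14 | 1,3-dioxoisoindolin-2-yl ester of acid 13 | O=C(ON1C(=O)c2ccccc2C1=O)[C@@H]1[C@@H](c2ccc(OC)cc2)Oc2cc3occc(=O)c3c(/C=C/c3ccc(OC)cc3)c21 | intermediate
15 | 1-bromo-3,5-dimethoxybenzene | COc1cc(Br)cc(OC)c1 | starting material
16 | (2S,3S)-3-(3,5-dimethoxyphenyl)-2-(4-methoxyphenyl)-4-[(E)-2-(4-methoxyphenyl)ethenyl]-2,3-dihydro-5H-furo[3,2-g]chromen-5-one | COc1cc(OC)cc(c1)[C@@H]1[C@@H](c2ccc(OC)cc2)Oc2cc3occc(=O)c3c(/C=C/c3ccc(OC)cc3)c21 | intermediate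
17 | (7S,2'S,3'S)-chromone-fused core: ring A fused to dihydrofuran 1 (2'-(4-methoxyphenyl), C3' bonded to ring B), to the seven-membered ring (C8H2, C7H-(4-methoxyphenyl), 3,5-dimethoxy ring B) and on a5–a6 to a 4H-pyran-4-one | COc1ccc([C@@H]2Cc3c4c(cc5occc(=O)c35)O[C@H](c3ccc(OC)cc3)[C@H]4c3cc(OC)cc(OC)c32)cc1 | intermediate
18 | (4-methoxyphenyl)boronic acid | COc1ccc(B(O)O)cc1 | starting material
19 | (7S,2'S,3'S,2''R)-flavanone: core 17 with the pyranone replaced by a 2''-(4-methoxyphenyl)chroman-4''-one (precursor of the key step) | COc1ccc([C@@H]2Cc3c4c(cc5c3C(=O)C[C@H](c3ccc(OC)cc3)O5)O[C@H](c3ccc(OC)cc3)[C@H]4c3cc(OC)cc(OC)c32)cc1 | intermediate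
20 | 4''-methoxy-2''H-chromene enol ether of 19 | COc1ccc([C@@H]2Cc3c4c(cc5c3C(OC)=C[C@H](c3ccc(OC)cc3)O5)O[C@H](c3ccc(OC)cc3)[C@H]4c3cc(OC)cc(OC)c32)cc1 | intermediate
21 | 4'',4''-dimethoxy-3''-[methoxy(phenyl)iodanyl] adduct, iodine trans to the C2'' aryl group | COc1ccc([C@@H]2Cc3c4c(cc5c3C(OC)(OC)[C@@H](I(OC)c3ccccc3)[C@H](c3ccc(OC)cc3)O5)O[C@H](c3ccc(OC)cc3)[C@H]4c3cc(OC)cc(OC)c32)cc1 | intermediate
22 | (7S,2'S,3'S,2''R,3''R)-methyl ester: core with trans methyl 2''-(4-methoxyphenyl)-2'',3''-dihydrobenzofuran-3''-carboxylate as dihydrofuran 2 (product of the key step) | COc1ccc([C@@H]2Cc3c4c(cc5c3[C@@H](C(=O)OC)[C@H](c3ccc(OC)cc3)O5)O[C@H](c3ccc(OC)cc3)[C@H]4c3cc(OC)cc(OC)c32)cc1 | intermediate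
23 | (7S,2'S,3'S,2''R,3''R)-carboxylic acid from 22 | COc1ccc([C@@H]2Cc3c4c(cc5c3[C@@H](C(=O)O)[C@H](c3ccc(OC)cc3)O5)O[C@H](c3ccc(OC)cc3)[C@H]4c3cc(OC)cc(OC)c32)cc1 | intermediate
24 | 1,3-dioxoisoindolin-2-yl ester of acid 23 | COc1ccc([C@@H]2Cc3c4c(cc5c3[C@@H](C(=O)ON3C(=O)c6ccccc6C3=O)[C@H](c3ccc(OC)cc3)O5)O[C@H](c3ccc(OC)cc3)[C@H]4c3cc(OC)cc(OC)c32)cc1 | intermediate
25 | hepta-O-methyl ether of the target (7S,2'S,3'S,2''R,3''R) | COc1ccc([C@@H]2Cc3c4c(cc5c3[C@@H](c3cc(OC)cc(OC)c3)[C@H](c3ccc(OC)cc3)O5)O[C@H](c3ccc(OC)cc3)[C@H]4c3cc(OC)cc(OC)c32)cc1 | intermediate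
26 | CNP0136963.1 (7S,2'S,3'S,2''R,3''R) | Oc1ccc([C@@H]2Cc3c4c(cc5c3[C@@H](c3cc(O)cc(O)c3)[C@H](c3ccc(O)cc3)O5)O[C@H](c3ccc(O)cc3)[C@H]4c3cc(O)cc(O)c32)cc1 | target

Total step count: 17. Longest linear sequence: 17 steps (from 1; the zinc reagents are made in the flask).

Steps most likely to fail

1. Step 13 (key step).
   - What may go wrong: the C2'' aryl group migrates or the ketone is simply dehydrogenated instead of ring A migrating; the trivalent iodine reagent attacks the dimethoxy-substituted rings; enol ether formation is slow at the peri-substituted ketone; acid opens the flavanone and erodes the C2'' configuration.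
   - Fallback, from 19 back to 22: at −78 °C, LiN(SiMe3)2 and 2,2,2-trifluoroethyl trifluoroacetate would convert 19 into the 3''-trifluoroacetyl flavanone F1. Methanesulfonyl azide and Et3N in MeCN would then give the 3''-diazo flavanone F2 (deacylative Regitz diazo transfer). Irradiation at 365 nm in methanol would trigger a Wolff rearrangement in which the same ring A carbon a6 migrates to C3''. The ketene F3 would be trapped by methanol and C3'' equilibrated to trans with DBU, which gives 22.

2. Step 11.
   - What may go wrong: the acid ionises the benzylic C2'–O bond of dihydrofuran 1 faster than it protonates the stilbene, so that five-membered closure onto the alkene or scrambling takes over; the cation is trapped by the pyranone carbonyl; ring B adds to the other face of C7.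
   - Fallback, from 16 back to 17: a Mukaiyama hydration (Mn(dpm)3 cat., PhSiH3, O2, i-PrOH, 0 °C) should put hydrogen on C8 and oxygen on C7, because the C7 radical is conjugated with the 4-methoxyphenyl ring whereas a C8 radical would sit next to the twisted, doubly ortho-substituted ring A. The resulting benzylic alcohol F4 (either C7 epimer) would be ionised with a catalytic Lewis acid (Bi(OTf)3, CH2Cl2/MeNO2, −20 °C), conditions too mild to open dihydrofuran 1, and the same Friedel–Crafts closure would give 17.

3. Step 10.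
   - What may go wrong: the hindered benzylic radical next to the styryl group is captured slowly, so that it dimerises, is reduced or fragments at the C2–O bond; the arylzinc reagent adds 1,4 to the pyranone under nickel catalysis.
   - Fallback, from 13 back to 16: the free acid 13 would be coupled directly with 1-iodo-3,5-dimethoxybenzene in a palladium-catalysed decarboxylative arylation (Pd(OAc)2, P(t-Bu)3, Cs2CO3, toluene, 110 °C). This is a two-electron pathway through a benzylic organopalladium species, known for 2-aryl-2,3-dihydrobenzofuran-3-carboxylic acids, and it should likewise give the trans product. This fallback makes no new compound (F0).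

Further compounds
F1 | step 13 | 3''-trifluoroacetyl derivative of flavanone 19 (C3'' unassigned, enolisable) | COc1ccc([C@@H]2Cc3c4c(cc5c3C(=O)C(C(=O)C(F)(F)F)[C@H](c3ccc(OC)cc3)O5)O[C@H](c3ccc(OC)cc3)[C@H]4c3cc(OC)cc(OC)c32)cc1
F2 | step 13 | 3''-diazo derivative of flavanone 19 | COc1ccc([C@@H]2Cc3c4c(cc5c3C(=O)C(=[N+]=[N-])[C@H](c3ccc(OC)cc3)O5)O[C@H](c3ccc(OC)cc3)[C@H]4c3cc(OC)cc(OC)c32)cc1
F3 | step 13 | ring-contracted ketene (C3''=C=O on dihydrofuran 2) | COc1ccc([C@@H]2Cc3c4c(cc5c3C(=C=O)[C@H](c3ccc(OC)cc3)O5)O[C@H](c3ccc(OC)cc3)[C@H]4c3cc(OC)cc(OC)c32)cc1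
F4 | step 11 | C7 benzylic alcohol from hydration of stilbene 16 (mixture of C7 epimers) | COc1cc(OC)cc(c1)[C@@H]1[C@@H](c2ccc(OC)cc2)Oc2cc3occc(=O)c3c(CC(O)c3ccc(OC)cc3)c21
F0 | step 10 | none | none
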